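The route rests on cutting C13–C16 of ring D (C8–C14–C13–C16–C15). Its precursor is a cis-fused spirolactone/cyclohexene carrying a propargylic alcohol arm on C8; there C16, C15, C8, C14 and the C13=C12 alkene form a hex-5-enyl array, so a stannyl-radical enyne cyclisation closes the bicyclo[3.2.1]octane across the 1,3-diaxial C8/C13 positions and delivers the C16=C17 methylene in the same operation. The precursor arises from a Diels–Alder reaction of butadiene with an α-formyl unsaturated spirolactone, whose centres are relayed from one catalytically set centre (C5). Exo-face hydride delivery finally sets C15.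

Key step: step 12

Remark on the chemistry: atoms are labelled by ent-kaurane numbering: ring A = C1–C5/C10, C6 = formyl carbon, lactone = C10–C20–O–C7(=O)–C8–C9, ring C = C8/C9/C11–C14, ring D = C8/C14/C13/C16/C15, C17 = exocyclic CH2.

Step 1
Reactants: 1 4,4-dimethylcyclohex-2-en-1-one; 2 hex-1-yne; 3 Eschenmoser's salt
Product: 6 (2R,3S)-2-[(dimethylamino)methyl]-3-[(E)-hex-1-enyl]-4,4-dimethylcyclohexan-1-one, via alkenylalane 4 (not isolated), via aluminium enolate 5 (not isolated)
Conditions: 2, i-Bu2AlH, heptane, 50 °C; then 1, copper thiophene-2-carboxylate (CuTC, C5H3CuO2S, 5 mol%), BINOL-derived bis(1-phenylethyl)phosphoramidite ligand (6 mol%, antipode chosen for the 3S adduct), Et2O, −30 °C; then 3, THF, −30 °C → rt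
Reagents that add atoms: none
Why: Copper-catalysed asymmetric conjugate addition of the alkenylalane sets C5 under ligand control, and the aluminium enolate is trapped regiospecifically at C10 by the iminium salt (Mannich reaction) anti to the new alkenyl group.

Step 2
Reactants: 6 (2R,3S)-2-[(dimethylamino)methyl]-3-[(E)-hex-1-enyl]-4,4-dimethylcyclohexan-1-one
Product: 8 (3R)-3-[(E)-hex-1-enyl]-4,4-dimethyl-2-methylidenecyclohexan-1-one, via ammonium iodide 7 (not isolated)
Conditions: MeI, Et2O, rt; then aq. NaHCO3, CH2Cl2, rt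
Reagents that add atoms: none
Why: Quaternisation of the Mannich base and mild base-induced β-elimination (Eschenmoser methylenation) should unveil the exocyclic C10=C20 enone without moving the double bond into the ring or touching C5.

Step 3
Reactants: 8 (3R)-3-[(E)-hex-1-enyl]-4,4-dimethyl-2-methylidenecyclohexan-1-one
Product: 9 (1S,3R)-3-[(E)-hex-1-enyl]-4,4-dimethyl-2-methylidenecyclohexan-1-ol
Conditions: NaBH4, CeCl3·7H2O, MeOH, −78 °C
Reagents that add atoms: none
Why: Luche reduction should give clean 1,2-reduction, with hydride entering anti to the 1,3-related C5 alkenyl arm so that the C1 hydroxyl ends up cis to it.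

Step 4
Reactants: 9 (1S,3R)-3-[(E)-hex-1-enyl]-4,4-dimethyl-2-methylidenecyclohexan-1-ol
Product: 10 8-[(E)-hex-1-enyl]-7,7-dimethyl-1-oxaspiro[2.5]octan-4-ol (hydroxyl, hexenyl group and epoxide oxygen mutually cis)
Conditions: VO(acac)2 (cat.), t-BuOOH, CH2Cl2, 0 °C → rt
Reagents that add atoms: tert-butyl hydroperoxide CC(C)(C)OO
Why: Hydroxyl-directed vanadium-catalysed epoxidation should touch only the allylic C10=C20 bond and leave the isolated hexenyl alkene; the new epoxide centre is erased in step 6.

Step 5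
Reactants: 10 8-[(E)-hex-1-enyl]-7,7-dimethyl-1-oxaspiro[2.5]octan-4-ol
Product: 11 4-methoxybenzyl ether of 10
Conditions: NaH, 4-methoxybenzyl chloride, Bu4NI (cat.), THF/DMF, 0 °C → rt
Reagents that add atoms: 4-methoxybenzyl chloride COc1ccc(CCl)cc1
Why: Williamson etherification installs a slim, base-stable C1 ether; epoxide migration would need substitution at the fully substituted C10 and should not compete.

Step 6
Reactants: 11 4-methoxybenzyl ether of 10; 12 2,2,2-trifluoroethyl acrylate
Product: 14 11-[(E)-hex-1-enyl]-7-[(4-methoxybenzyl)oxy]-10,10-dimethyl-2-oxaspiro[5.5]undecan-3-one (C9 trans to O1 and to the hexenyl group), via hydroxy ester 13 (not isolated)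
Conditions: Cp2TiCl2 (20 mol%), Zn dust, 2,4,6-collidine hydrochloride, 12 (5 equiv), THF, rt
Reagents that add atoms: none
Why: Titanocene chloride Cp2TiCl (trivalent titanium) opens the epoxide homolytically to the tertiary C10 radical, which undergoes Giese addition to the acrylate on the face opposite the cis C1 ether and C5 arm, and the C20 alkoxide then closes the δ-lactone on the activated ester, which sets the spiro centre C10.

Step 7
Reactants: 14 11-[(E)-hex-1-enyl]-7-[(4-methoxybenzyl)oxy]-10,10-dimethyl-2-oxaspiro[5.5]undecan-3-one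
Product: 16 11-(dimethoxymethyl)-7-[(4-methoxybenzyl)oxy]-10,10-dimethyl-2-oxaspiro[5.5]undecan-3-one, via aldehyde 15 (not isolated)
Conditions: O3, CH2Cl2, −78 °C (stopped at first excess); PPh3; then HC(OMe)3, PPTS, rt
Reagents that add atoms: ozone [O-][O+]=O; trimethyl orthoformate COC(OC)OC
Why: Ozonolysis cleaves the only alkene to the C6 aldehyde, which is acetalised in the same pot so that C5 is never exposed to base and C6 stays masked until the end.

Step 8
Reactants: 16 11-(dimethoxymethyl)-7-[(4-methoxybenzyl)oxy]-10,10-dimethyl-2-oxaspiro[5.5]undecan-3-one; 17 2,2,2-trifluoroethyl formate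
Product: 18 (Z)-4-(hydroxymethylidene) derivative of 16
Conditions: LiN(i-Pr)2 (2.2 equiv), THF, −78 °C; 17; then AcOH
Reagents that add atoms: none
Why: Claisen-type C-formylation of the lactone enolate at its only enolisable position C8 introduces C15, and the product should rest as the hydrogen-bonded enol.

Step 9
Reactants: 18 (Z)-4-(hydroxymethylidene) derivative of 16
Product: 21 11-(dimethoxymethyl)-7-[(4-methoxybenzyl)oxy]-10,10-dimethyl-3-oxo-2-oxaspiro[5.5]undec-4-ene-4-carbaldehyde, via selenide 19 (not isolated), via selenoxide 20 (not isolated)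
Conditions: PhSeCl, pyridine, CH2Cl2, 0 °C; then 30% H2O2, 0 °C → rt
Reagents that add atoms: none
Why: Selenenylation of the enol at C8, oxidation and selenoxide syn-elimination toward the only β-hydrogens (C9) should give the doubly activated C8=C9 dienophile.

Step 10
Reactants: 21 11-(dimethoxymethyl)-7-[(4-methoxybenzyl)oxy]-10,10-dimethyl-3-oxo-2-oxaspiro[5.5]undec-4-ene-4-carbaldehyde; 22 buta-1,3-diene
Product: 23 Diels–Alder adduct (cis-fused lactone/cyclohexene with C12=C13 and an angular C8 formyl group cis to H9)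
Conditions: 22 (excess), ZnCl2 (1 equiv), Et2O/CH2Cl2, sealed tube, 0 °C → rt
Reagents that add atoms: none
Why: Lewis-acid-promoted Diels–Alder reaction of the alkylidene 1,3-dicarbonyl with the symmetric diene forms ring C; suprafacial addition makes H9 and the formyl group cis, and the diene should approach the lactone face syn to the slim C1 ether and away from the C5 acetal arm buttressed by the C4 methyls, which sets C9 and C8 relative to C10.

Step 11
Reactants: 23 Diels–Alder adduct; 24 ethynylmagnesium bromide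
Product: 25 propargylic alcohol C8–CH(OH)–C≡CH (drawn as the 15-epimer expected from chelation control)
Conditions: HC≡CMgBr (0.5 M in THF), THF, −78 → −40 °C; then H2O
Reagents that add atoms: none
Why: Grignard addition to the aldehyde should outpace attack on the lactone; magnesium chelation between the two carbonyls should favour the drawn C15 epimer, but this centre is erased in step 13 so either epimer serves.

Step 12
Reactants: 25 propargylic alcohol C8–CH(OH)–C≡CH
Product: 27 tetracyclic 16-methylidene-15-ol (15-epi; C1 PMB ether; C6 dimethyl acetal), via vinylstannane 26 (not isolated)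
Conditions: Bu3SnH (1.3 equiv), Et3B (0.2 equiv), air, PhMe (0.02 M), 0 °C → rt; then TsOH·H2O, MeOH/CH2Cl2, 0 °C
Reagents that add atoms: none
Why: Tributylstannyl radical adds reversibly to the terminal alkyne carbon C17 to give the σ-vinyl radical at C16, which attacks C13 of the ring C alkene (hex-5-enyl array C16–C15–C8–C14–C13=C12); the C12 radical is quenched by the stannane and the vinylstannane is protodestannylated with retention to unveil the C16=C17 methylene. The closest known reaction type is the stannyl-radical cyclisation of 1,6-enynes to alkylidenecyclopentanes, as used for bicyclo[3.2.1]octanes. Ring D is closed in the 5-exo-trig mode across the 1,3-diaxial C8 and C13 positions of ring C, so the new C13 centre is dictated by the quaternary C8 centre because the two-atom bridge can only span one face. C15 is not created here and its configuration is irrelevant because step 13 erases it. The step needs 5-exo attack at C13 to beat attack at C12 (bicyclo[2.2.2]octane), 1,5-hydrogen transfer from C11 and premature reduction of the vinyl radical; the shorter tether to C13, low-temperature triethylborane initiation and dilute stannane should secure this.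

Step 13
Reactants: 27 tetracyclic 16-methylidene-15-ol
Product: 28 tetracyclic 16-methylidene-15-ketone (C1 PMB ether; C6 dimethyl acetal)
Conditions: Dess–Martin periodinane, NaHCO3, CH2Cl2, 0 °C → rt
Reagents that add atoms: none
Why: Dess–Martin oxidation of the allylic alcohol gives the α-methylene ketone and removes the C15 stereocentre, so both epimers converge.

Step 14
Reactants: 28 tetracyclic 16-methylidene-15-ketone
Product: 29 1-hydroxy 15-ketone (C6 dimethyl acetal)
Conditions: DDQ, CH2Cl2/pH 7 phosphate buffer, 0 °C → rt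
Reagents that add atoms: none
Why: Oxidative cleavage of the electron-rich benzyl ether by DDQ frees the C1 hydroxyl without acid, so the acetal and the enone should survive.

Step 15
Reactants: 29 1-hydroxy 15-ketone
Product: 30 1-acetoxy 15-ketone (C6 dimethyl acetal)
Conditions: Ac2O, pyridine, DMAP (cat.), CH2Cl2, 0 °C → rt
Reagents that add atoms: acetic anhydride CC(=O)OC(C)=O
Why: Acylation of the only free hydroxyl installs the C1 acetate before the C15 hydroxyl exists, which avoids differentiating two secondary alcohols.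

Step 16
Reactants: 30 1-acetoxy 15-ketone
Product: 31 dimethyl acetal of the target (15-hydroxyl endo)
Conditions: NaBH4, CeCl3·7H2O, MeOH, −78 °C
Reagents that add atoms: none
Why: Luche 1,2-reduction; hydride should attack the C15 carbonyl from the exo face (the side of the one-carbon bridge C14) because the endo face is screened by the axial hydrogen on C11, which places the hydroxyl endo as in the target, while acetate and lactone are inert at this temperature.

Step 17
Reactants: 31 dimethyl acetal of the target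
Product: 32 CNP0117386.1
Conditions: 1 M aq. HCl, THF, 0 °C → rt
Reagents that add atoms: water O
Why: Acid hydrolysis of the dimethyl acetal releases the C6 aldehyde under conditions that should leave the acetate, the lactone, the allylic alcohol and the C5 configuration intact.

Compound list
1 | 4,4-dimethylcyclohex-2-en-1-one | CC1(C)CCC(=O)C=C1 | starting material
2 | hex-1-yne | C#CCCCC | starting material
3 | N,N-dimethylmethyleneiminium iodide (Eschenmoser's salt) | C[N+](C)=C.[I-] | starting material
4 | (E)-hex-1-enyl(diisobutyl)alane | CCCC/C=C/[Al](CC(C)C)CC(C)C | intermediate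
5 | diisobutylaluminium (3S)-3-[(E)-hex-1-enyl]-4,4-dimethylcyclohex-1-en-1-olate | CCCC/C=C/[C@H]1C=C(O[Al](CC(C)C)CC(C)C)CCC1(C)C | intermediate
6 | (2R,3S)-2-[(dimethylamino)methyl]-3-[(E)-hex-1-enyl]-4,4-dimethylcyclohexan-1-one | CN(C)C[C@@H]1C(=O)CCC(C)(C)[C@H]1/C=C/CCCC | intermediate
7 | {[(1R,6S)-6-[(E)-hex-1-enyl]-5,5-dimethyl-2-oxocyclohexyl]methyl}trimethylammonium iodide | C[N+](C)(C)C[C@@H]1C(=O)CCC(C)(C)[C@H]1/C=C/CCCC.[I-] | intermediate
8 | (3R)-3-[(E)-hex-1-enyl]-4,4-dimethyl-2-methylidenecyclohexan-1-one | C=C1C(=O)CCC(C)(C)[C@H]1/C=C/CCCC | intermediate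
9 | (1S,3R)-3-[(E)-hex-1-enyl]-4,4-dimethyl-2-methylidenecyclohexan-1-ol (1,3-cis) | C=C1[C@@H](O)CCC(C)(C)[C@H]1/C=C/CCCC | intermediate
10 | 8-[(E)-hex-1-enyl]-7,7-dimethyl-1-oxaspiro[2.5]octan-4-ol (hydroxyl, hexenyl and epoxide oxygen cis) | C1O[C@]12[C@@H](O)CCC(C)(C)[C@H]2/C=C/CCCC | intermediate
11 | 4-methoxybenzyl ether of 10 | C1O[C@]12[C@@H](OCc3ccc(OC)cc3)CCC(C)(C)[C@H]2/C=C/CCCC | intermediate
12 | 2,2,2-trifluoroethyl acrylate | C=CC(=O)OCC(F)(F)F | starting material
13 | 2,2,2-trifluoroethyl 3-{1-(hydroxymethyl)-6-[(E)-hex-1-enyl]-2-[(4-methoxybenzyl)oxy]-5,5-dimethylcyclohexyl}propanoate (propanoate arm trans to O1 and hexenyl) | OC[C@@]1(CCC(=O)OCC(F)(F)F)[C@@H](OCc2ccc(OC)cc2)CCC(C)(C)[C@H]1/C=C/CCCC | intermediate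
14 | 11-[(E)-hex-1-enyl]-7-[(4-methoxybenzyl)oxy]-10,10-dimethyl-2-oxaspiro[5.5]undecan-3-one (C9 trans to O1 and hexenyl; O1, C6 arm and C20 cis) | O=C1CC[C@]2(CO1)[C@@H](OCc3ccc(OC)cc3)CCC(C)(C)[C@H]2/C=C/CCCC | intermediate
15 | 7-[(4-methoxybenzyl)oxy]-10,10-dimethyl-3-oxo-2-oxaspiro[5.5]undecane-11-carbaldehyde | O=C1CC[C@]2(CO1)[C@@H](OCc3ccc(OC)cc3)CCC(C)(C)[C@H]2C=O | intermediate
16 | 11-(dimethoxymethyl)-7-[(4-methoxybenzyl)oxy]-10,10-dimethyl-2-oxaspiro[5.5]undecan-3-one | O=C1CC[C@]2(CO1)[C@@H](OCc3ccc(OC)cc3)CCC(C)(C)[C@H]2C(OC)OC | intermediate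
17 | 2,2,2-trifluoroethyl formate | O=COCC(F)(F)F | starting material
18 | (Z)-4-(hydroxymethylidene) derivative of 16 (enol of the C8 formyl lactone) | O=C1OC[C@@]2(C/C1=C/O)[C@@H](OCc3ccc(OC)cc3)CCC(C)(C)[C@H]2C(OC)OC | intermediate
19 | 4-formyl-4-(phenylselanyl) derivative of 16 (either C8 epimer; centre destroyed in the same step) | O=CC1([Se]c2ccccc2)C[C@]3(COC1=O)[C@@H](OCc4ccc(OC)cc4)CCC(C)(C)[C@H]3C(OC)OC | intermediate
20 | selenoxide of 19 | O=CC1([Se](=O)c2ccccc2)C[C@]3(COC1=O)[C@@H](OCc4ccc(OC)cc4)CCC(C)(C)[C@H]3C(OC)OC | intermediate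
21 | 11-(dimethoxymethyl)-7-[(4-methoxybenzyl)oxy]-10,10-dimethyl-3-oxo-2-oxaspiro[5.5]undec-4-ene-4-carbaldehyde | O=CC1=C[C@]2(COC1=O)[C@@H](OCc3ccc(OC)cc3)CCC(C)(C)[C@H]2C(OC)OC | intermediate
22 | buta-1,3-diene | C=CC=C | starting material
23 | Diels–Alder adduct: rings A, lactone and C; C12=C13; C8 formyl cis to H9; C11 and C14 on the lactone face of C1 | C1=CC[C@@H]3[C@](C1)(C(=O)OC[C@]32[C@@H](OCc4ccc(OC)cc4)CCC(C)(C)[C@H]2C(OC)OC)C=O | intermediate
24 | ethynylmagnesium bromide | C#C[Mg]Br | starting material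
25 | propargylic alcohol of 23 (C8–CH(OH)–C≡CH; 15-epi drawn) | C1=CC[C@@H]3[C@](C1)(C(=O)OC[C@]32[C@@H](OCc4ccc(OC)cc4)CCC(C)(C)[C@H]2C(OC)OC)[C@@H](O)C#C | intermediate
26 | tetracyclic 16-[(tributylstannyl)methylidene]-15-ol (tin cis to C13; alkene geometry immaterial) | CCCC[Sn](CCCC)(CCCC)/C=C1\[C@@H]2CC[C@@H]3[C@](C2)(C(=O)OC[C@]32[C@@H](OCc4ccc(OC)cc4)CCC(C)(C)[C@H]2C(OC)OC)[C@H]1O | intermediate
27 | tetracyclic 16-methylidene-15-ol (15-epi; 1-O-PMB; C6 dimethyl acetal) | C=C1[C@@H]2CC[C@@H]3[C@](C2)(C(=O)OC[C@]32[C@@H](OCc4ccc(OC)cc4)CCC(C)(C)[C@H]2C(OC)OC)[C@H]1O | intermediate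
28 | tetracyclic 16-methylidene-15-ketone (1-O-PMB; C6 dimethyl acetal) | C=C1[C@@H]2CC[C@@H]3[C@](C2)(C(=O)OC[C@]32[C@@H](OCc4ccc(OC)cc4)CCC(C)(C)[C@H]2C(OC)OC)C1=O | intermediate
29 | 1-hydroxy 16-methylidene-15-ketone (C6 dimethyl acetal) | C=C1[C@@H]2CC[C@@H]3[C@](C2)(C(=O)OC[C@]32[C@@H](O)CCC(C)(C)[C@H]2C(OC)OC)C1=O | intermediate
30 | 1-acetoxy 16-methylidene-15-ketone (C6 dimethyl acetal) | C=C1[C@@H]2CC[C@@H]3[C@](C2)(C(=O)OC[C@]32[C@@H](OC(C)=O)CCC(C)(C)[C@H]2C(OC)OC)C1=O | intermediate
31 | dimethyl acetal of the target (1-acetoxy; endo 15-hydroxyl) | C=C1[C@@H]2CC[C@@H]3[C@](C2)(C(=O)OC[C@]32[C@@H](OC(C)=O)CCC(C)(C)[C@H]2C(OC)OC)[C@@H]1O | intermediate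
32 | CNP0117386.1 (1-acetoxy-15-hydroxy-6-oxo-6,7-seco-ent-kaur-16-en-7,20-olide) | C=C1[C@@H]2CC[C@@H]3[C@](C2)(C(=O)OC[C@]32[C@@H](OC(C)=O)CCC(C)(C)[C@H]2C=O)[C@@H]1O | target

Total step count: 17. Longest linear sequence: 17 steps (1 → 32; all other inputs are commercial).

Steps most likely to fail

Step 12. The σ-vinyl radical may be reduced before it closes the ring, may abstract the allylic hydrogen on C11 (1,5-hydrogen transfer), or the cyclised C12 radical may rearrange by a homoallyl shift toward the bicyclo[2.2.2]octane. The fallback leaves the radical manifold and sets out from 25. Treatment with Pd2(dba)3·CHCl3 (zerovalent palladium), tri-o-tolylphosphine, AcOH and Et3SiH in benzene at 25–50 °C should generate a palladium hydride that adds across the alkyne with palladium on C16. Syn-carbopalladation of C12=C13 then closes ring D 5-exo, and the silane reduces the C12–Pd bond. This comes back to the route at 27 directly, so the fallback makes no new compound (F0).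

Step 6. The tertiary C10 radical may be reduced by a second titanocene and lose a neighbouring oxygen function by β-elimination before it adds to the acrylate, or the face selectivity at C10 may erode. The fallback generates the same radical without a low-valent metal and sets out from 11. Opening of the epoxide at its CH2 terminus with CsOAc/AcOH in DMF at 80 °C should give the tertiary alcohol with a primary acetate, hydroxy acetate F1. Acylation with methyl chlorooxoacetate (Et3N, DMAP) gives the methyl oxalate F2, and one equivalent of CsOH in aqueous THF at 0 °C gives the caesium oxalate F3. Visible-light photoredox fragmentation (Ir[dF(CF3)ppy]2(dtbbpy)PF6, blue light, DME/DMF/H2O) in the presence of 12 should release the C10 radical, which adds to the acrylate anti to the C1 ether and the C5 arm to give the Giese ester F4. K2CO3 in MeOH removes the acetate and the freed C20 hydroxyl lactonises, which comes back to the route at 14.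

Step 1. Alkenyl transfer to the neopentyl β-carbon may proceed with insufficient enantioselectivity, or isobutyl transfer may compete. The fallback takes the stereocentre from a kinetic resolution and sets out from 1. The same hydroalumination, conjugate addition (CuTC with PPh3, no chiral ligand) and iminium trapping give the racemic aluminium enolate F5 and the racemic Mannich base F6. Methylation and elimination through the racemic ammonium iodide F7 give the racemic enone F8, and Luche reduction gives the racemic cis allylic alcohol F9. Sharpless kinetic resolution (Ti(OiPr)4, diisopropyl tartrate as the single enantiomer that gives 10, t-BuOOH 0.55 equiv, 4 Å molecular sieves, CH2Cl2, −20 °C) should epoxidise only the (1S,3R)-enantiomer. This comes back to the route at 10, and the slow-reacting enantiomer is recovered unchanged.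

Further compounds
F0 | step 12 | none | none
F1 | step 6 | hydroxy acetate: {1-hydroxy-6-[(E)-hex-1-enyl]-2-[(4-methoxybenzyl)oxy]-5,5-dimethylcyclohexyl}methyl acetate | CC(=O)OC[C@]1(O)[C@@H](OCc2ccc(OC)cc2)CCC(C)(C)[C@H]1/C=C/CCCC
F2 | step 6 | methyl oxalate of F1 | COC(=O)C(=O)O[C@@]1(COC(C)=O)[C@@H](OCc2ccc(OC)cc2)CCC(C)(C)[C@H]1/C=C/CCCC
F3 | step 6 | caesium oxalate of F1 | [Cs+].[O-]C(=O)C(=O)O[C@@]1(COC(C)=O)[C@@H](OCc2ccc(OC)cc2)CCC(C)(C)[C@H]1/C=C/CCCC
F4 | step 6 | Giese ester: 2,2,2-trifluoroethyl 3-{1-(acetoxymethyl)-6-[(E)-hex-1-enyl]-2-[(4-methoxybenzyl)oxy]-5,5-dimethylcyclohexyl}propanoate | CC(=O)OC[C@@]1(CCC(=O)OCC(F)(F)F)[C@@H](OCc2ccc(OC)cc2)CCC(C)(C)[C@H]1/C=C/CCCC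
F5 | step 1 | racemic aluminium enolate (racemate of 5) | CCCC/C=C/[C@H]1C=C(O[Al](CC(C)C)CC(C)C)CCC1(C)C.CCCC/C=C/[C@@H]1C=C(O[Al](CC(C)C)CC(C)C)CCC1(C)C
F6 | step 1 | racemic trans Mannich base (racemate of 6) | CN(C)C[C@@H]1C(=O)CCC(C)(C)[C@H]1/C=C/CCCC.CN(C)C[C@H]1C(=O)CCC(C)(C)[C@@H]1/C=C/CCCC
F7 | step 1 | racemic ammonium iodide (racemate of 7) | C[N+](C)(C)C[C@@H]1C(=O)CCC(C)(C)[C@H]1/C=C/CCCC.C[N+](C)(C)C[C@H]1C(=O)CCC(C)(C)[C@@H]1/C=C/CCCC.[I-].[I-]
F8 | step 1 | racemic enone (racemate of 8) | C=C1C(=O)CCC(C)(C)[C@H]1/C=C/CCCC.C=C1C(=O)CCC(C)(C)[C@@H]1/C=C/CCCC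
F9 | step 1 | racemic cis allylic alcohol (racemate of 9) | C=C1[C@@H](O)CCC(C)(C)[C@H]1/C=C/CCCC.C=C1[C@H](O)CCC(C)(C)[C@@H]1/C=C/CCCC
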